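**Retrosynthetic overview**

1. The free phenols are unmasked last: the ring-B methoxymethyl ether by acid, and the C5/C8 pair by oxidising the para-dimethoxyarene to the quinone and reducing it again. Before that, a Claisen–Schmidt condensation of the (S)-6-acetylchromene with 4-(methoxymethoxy)benzaldehyde makes the enone.
2. The (S)-6-acetylchromene comes from its racemate by kinetic resolution (Jacobsen–Katsuki epoxidation of the unwanted enantiomer). The acetyl group and the side-chain carbinol come from one MeMgBr addition to a 6-formyl chromene ester (Vilsmeier–Haack formylation at C6), followed by MnO2.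
3. The pyran ring (O1, C2, C3, C4, C4a, C8a) is the only ring that is made. It arises from 3,6-dimethoxybenzyne and a β,β-disubstituted enal through a four-membered benzoxete (O1, C4, C4a, C8a), which is enlarged by C3 and C2 (4π opening, oxa-6π closure).
4. Enabling feature: O1 and C4 sit on neighbouring arene carbons C8a/C4a (an aryne), and O1–C4–C3–C2 is an enal skeleton whose β-carbon becomes the quaternary C2. The C5 and C8 oxygens flank the aryne symmetrically, so no regiochemical question arises.
5. Building blocks: the enal from methyl 5-oxohexanoate (formylolefination), and the ortho-silylaryl triflate from 2,5-dimethoxyphenol (carbamate, ortho-silylation, triflation). Both benzene rings are bought.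

Key step: step 5

Remark: C2 is (S) as drawn. Because the ring-forming event passes through a planar intermediate, the configuration is secured afterwards by a catalytic kinetic resolution, whose sense is assigned from the usual side-on approach model for salen-manganese oxidants.

Step 1
Reactants: 1 methyl 5-oxohexanoate; 2 diethyl [(E)-2-(cyclohexylamino)ethenyl]phosphonate
Product: 4 methyl 5-methyl-7-oxohept-5-enoate (E/Z mixture), via N-cyclohexyl azadiene 3 (not isolated)
Conditions: NaH, THF, 0 °C to reflux (anion of 2 preformed); then aq. oxalic acid, rt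
Reagents that add atoms: water, O
Why: Horner–Wadsworth–Emmons-type formylolefination, in which the sodium salt of the enamine phosphonate adds to the ketone (the ester is far less electrophilic) and loses diethyl phosphate to give azadiene 3, which mild acid hydrolyses to the enal; the E/Z mixture is immaterial because this carbon becomes sp3 in step 5.

Step 2
Reactants: 5 2,5-dimethoxyphenol
Product: 6 2,5-dimethoxyphenyl N-isopropylcarbamate
Conditions: i-PrNCO, Et3N (cat.), CH2Cl2, rt
Reagents that add atoms: isopropyl isocyanate, CC(C)N=C=O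
Why: Base-catalysed addition of the phenol to the isocyanate gives the N-isopropyl carbamate, a strong directing group for ortho-metalation that can later be removed under mild conditions.

Step 3
Reactants: 6 2,5-dimethoxyphenyl N-isopropylcarbamate
Product: 10 3,6-dimethoxy-2-(trimethylsilyl)phenyl N-isopropylcarbamate, via N-silyl carbamate 7 (not isolated), via ortho-lithiated carbamate 8 (not isolated), via doubly silylated carbamate 9 (not isolated)
Conditions: TMSOTf, TMEDA, Et2O, 0 °C to rt; n-BuLi, TMEDA, −78 °C; TMSCl, −78 °C to rt; aq. NaHSO4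
Reagents that add atoms: chlorotrimethylsilane, C[Si](C)(C)Cl
Why: Directed ortho-metalation, in which after in situ N-silylation the carbamate and the neighbouring methoxy group together direct lithiation to the only free ortho position between them and TMSCl traps the aryllithium; the N-silyl group falls off on aqueous work-up.

Step 4
Reactants: 10 3,6-dimethoxy-2-(trimethylsilyl)phenyl N-isopropylcarbamate
Product: 12 3,6-dimethoxy-2-(trimethylsilyl)phenyl trifluoromethanesulfonate, via silylphenoxide 11 (not isolated)
Conditions: Et2NH, DBU, MeCN, 40 °C; then PhNTf2, rt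
Reagents that add atoms: N-phenylbis(trifluoromethanesulfonimide), O=S(=O)(N(c1ccccc1)S(=O)(=O)C(F)(F)F)C(F)(F)F
Why: Base-induced E1cB cleavage of the N–H carbamate (the isocyanate is trapped by diethylamine as a urea) frees the hindered phenoxide, which PhNTf2 sulfonylates to the ortho-silylaryl triflate that serves as aryne precursor.

Step 5
Reactants: 12 3,6-dimethoxy-2-(trimethylsilyl)phenyl trifluoromethanesulfonate; 4 methyl 5-methyl-7-oxohept-5-enoate (E/Z mixture)
Product: 16 rac-methyl 4-(5,8-dimethoxy-2-methyl-2H-chromen-2-yl)butanoate, via 3,6-dimethoxybenzyne 13 (not isolated), via alkenylbenzoxete 14 (not isolated), via o-quinone methide 15 (not isolated)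
Conditions: CsF, MeCN, 50 °C; 12 added slowly to an excess of 4
Reagents that add atoms: none
Why: CsF removes the silyl group of 12 and triflate leaves to give the symmetric aryne 13; the aldehyde oxygen of 4 adds to one aryne carbon and the resulting aryl anion closes on the carbonyl carbon (stepwise polar [2+2]), which forms the four-membered benzoxete 14 made of O1, C4, C4a and C8a. 14 opens by 4π electrocyclic ring-opening to the o-quinone methide 15, and its 1-oxatriene (O1=C8a–C4a=C4–C3=C2) closes by thermal oxa-6π electrocyclisation with formation of the O1–C2 bond, so that the four-membered ring is enlarged by C3 and C2 to the six-membered 2H-pyran while the benzene ring is restored. The closest known reaction type is the union of arynes with α,β-unsaturated aldehydes to 2H-chromenes by this [2+2]/ring-opening/6π sequence, itself related to aryne insertion into the C=O bond of formamides. C2 is created from the planar, achiral quinone methide, so no element controls it and 16 is formed as the racemate; the configuration is fixed in step 9. No regiochemical question arises, because the two methoxy groups beside the triple bond make both aryne carbons equivalent (either sense of addition gives 16) while their inductive pull makes the aryne electrophilic enough for the weakly nucleophilic carbonyl oxygen, and the E/Z mixture of 4 converges because its β-carbon becomes sp3. The step needs aldehyde-over-ester chemoselectivity and 1:1 over 2:1 aryne incorporation, which the inert ester, the slow release of 13 and the fast intramolecular closure of 15 should secure.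

Step 6
Reactants: 16 rac-methyl 4-(5,8-dimethoxy-2-methyl-2H-chromen-2-yl)butanoate
Product: 18 rac-methyl 4-(6-formyl-5,8-dimethoxy-2-methyl-2H-chromen-2-yl)butanoate, via aryl iminium chloride 17 (not isolated)
Conditions: POCl3, DMF, 0 to 40 °C; then aq. NaOAc
Reagents that add atoms: N,N-dimethylformamide, CN(C)C=O; water, O
Why: Vilsmeier–Haack formylation, an electrophilic aromatic substitution in which C6 (ortho to the 5-methoxy group and para to the ring oxygen O1) is activated by two oxygen donors whereas C7 is activated by one only, and the weak iminium electrophile should leave the C3=C4 bond and the ester untouched.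

Step 7
Reactants: 18 rac-methyl 4-(6-formyl-5,8-dimethoxy-2-methyl-2H-chromen-2-yl)butanoate
Product: 20 rac-5-[6-(1-hydroxyethyl)-5,8-dimethoxy-2-methyl-2H-chromen-2-yl]-2-methylpentan-2-ol (mixture of carbinol epimers), via methyl ketone 19 (not isolated)
Conditions: MeMgBr (excess), THF, 0 °C to rt; aq. NH4Cl
Reagents that add atoms: methylmagnesium bromide, C[Mg]Br
Why: Grignard addition, in which excess MeMgBr adds once to the aldehyde and twice to the methyl ester (through ketone 19), so one operation delivers the methyl of the future acetyl group and the tertiary carbinol of the side chain; the secondary carbinol centre is formed without control and is erased in step 8.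

Step 8
Reactants: 20 rac-5-[6-(1-hydroxyethyl)-5,8-dimethoxy-2-methyl-2H-chromen-2-yl]-2-methylpentan-2-ol
Product: 21 rac-1-[2-(4-hydroxy-4-methylpentyl)-5,8-dimethoxy-2-methyl-2H-chromen-6-yl]ethanone
Conditions: MnO2, CH2Cl2, rt
Reagents that add atoms: none
Why: Chemoselective MnO2 oxidation of the electron-rich benzylic secondary alcohol to the aryl methyl ketone; the tertiary alcohol cannot be oxidised and the chromene double bond is inert to this oxidant.

Step 9
Reactants: 21 rac-1-[2-(4-hydroxy-4-methylpentyl)-5,8-dimethoxy-2-methyl-2H-chromen-6-yl]ethanone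
Product: 22 1-[(2S)-2-(4-hydroxy-4-methylpentyl)-5,8-dimethoxy-2-methyl-2H-chromen-6-yl]ethanone
Conditions: (S,S)-[N,N'-bis(3,5-di-tert-butylsalicylidene)-1,2-cyclohexanediaminato]MnCl (C36H52ClMnN2O2, cat.), m-CPBA, NMO, CH2Cl2, −78 °C; stopped past half conversion, epoxide removed by chromatography
Reagents that add atoms: none
Why: Kinetic resolution by Jacobsen–Katsuki epoxidation, in which the (S,S)-catalyst should deliver oxygen to the face of C3=C4 that leads to the (3S,4S)-epoxide, a face that is open in (R)-21 (large C2 chain on the far side) but shielded by that chain in (S)-21, so the (R)-enantiomer is epoxidised and (S)-21 (= 22) is recovered; this selection fixes the configuration at C2.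

Step 10
Reactants: 22 1-[(2S)-2-(4-hydroxy-4-methylpentyl)-5,8-dimethoxy-2-methyl-2H-chromen-6-yl]ethanone; 23 4-(methoxymethoxy)benzaldehyde
Product: 25 (2E)-1-[(2S)-2-(4-hydroxy-4-methylpentyl)-5,8-dimethoxy-2-methyl-2H-chromen-6-yl]-3-[4-(methoxymethoxy)phenyl]prop-2-en-1-one, via aldol adduct 24 (not isolated)
Conditions: KOH, EtOH/H2O, rt
Reagents that add atoms: none
Why: Claisen–Schmidt condensation, in which the enolate of the methyl ketone adds to the non-enolisable aldehyde 23 and the aldol 24 dehydrates (E1cB) to the thermodynamically favoured (E)-enone; C2 is not touched by base.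

Step 11
Reactants: 25 (2E)-1-[(2S)-2-(4-hydroxy-4-methylpentyl)-5,8-dimethoxy-2-methyl-2H-chromen-6-yl]-3-[4-(methoxymethoxy)phenyl]prop-2-en-1-one
Product: 27 (2E)-1-[(2S)-5,8-dihydroxy-2-(4-hydroxy-4-methylpentyl)-2-methyl-2H-chromen-6-yl]-3-[4-(methoxymethoxy)phenyl]prop-2-en-1-one, via chromene-5,8-quinone 26 (not isolated)
Conditions: (NH4)2Ce(NO3)6, MeCN/H2O, 0 °C; then aq. Na2S2O4
Reagents that add atoms: water, O
Why: Oxidative demethylation of the para-dimethoxy pair at C5/C8 by ceric ammonium nitrate should give para-quinone 26 (the electron-poorer ring B and the enone are harder to oxidise), and dithionite reduces it in the same flask to the hydroquinone, which unmasks both phenols without acid or Lewis acid.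

Step 12
Reactants: 27 (2E)-1-[(2S)-5,8-dihydroxy-2-(4-hydroxy-4-methylpentyl)-2-methyl-2H-chromen-6-yl]-3-[4-(methoxymethoxy)phenyl]prop-2-en-1-one
Product: 28 (2E)-1-[(2S)-5,8-dihydroxy-2-(4-hydroxy-4-methylpentyl)-2-methyl-2H-chromen-6-yl]-3-(4-hydroxyphenyl)prop-2-en-1-one (target)
Conditions: HCl (cat.), MeOH, 0 °C to rt, argon
Reagents that add atoms: none
Why: Acid-catalysed acetal exchange removes the methoxymethyl ether as dimethoxymethane under conditions mild enough for the chromene, the tertiary alcohol and the 2'-hydroxychalcone.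

**Compound list**

1 | methyl 5-oxohexanoate | COC(=O)CCCC(C)=O | starting material
2 | diethyl [(E)-2-(cyclohexylamino)ethenyl]phosphonate | CCOP(=O)(OCC)/C=C/NC1CCCCC1 | starting material
3 | methyl 7-(cyclohexylimino)-5-methylhept-5-enoate (E/Z, not isolated) | COC(=O)CCCC(C)=CC=NC1CCCCC1 | intermediate
4 | methyl 5-methyl-7-oxohept-5-enoate (E/Z mixture) | COC(=O)CCCC(C)=CC=O | intermediate
5 | 2,5-dimethoxyphenol | COc1ccc(OC)c(O)c1 | starting material
6 | 2,5-dimethoxyphenyl N-isopropylcarbamate | COc1ccc(OC)c(OC(=O)NC(C)C)c1 | intermediate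
7 | 2,5-dimethoxyphenyl N-isopropyl-N-(trimethylsilyl)carbamate (not isolated) | COc1ccc(OC)c(OC(=O)N(C(C)C)[Si](C)(C)C)c1 | intermediate
8 | 6-lithio derivative of 7 (not isolated) | COc1ccc(OC)c(OC(=O)N(C(C)C)[Si](C)(C)C)c1[Li] | intermediate
9 | 3,6-dimethoxy-2-(trimethylsilyl)phenyl N-isopropyl-N-(trimethylsilyl)carbamate (not isolated) | COc1ccc(OC)c(OC(=O)N(C(C)C)[Si](C)(C)C)c1[Si](C)(C)C | intermediate
10 | 3,6-dimethoxy-2-(trimethylsilyl)phenyl N-isopropylcarbamate | COc1ccc(OC)c(OC(=O)NC(C)C)c1[Si](C)(C)C | intermediate
11 | 3,6-dimethoxy-2-(trimethylsilyl)phenol, present as its amidinium phenoxide (not isolated) | COc1ccc(OC)c(O)c1[Si](C)(C)C | intermediate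
12 | 3,6-dimethoxy-2-(trimethylsilyl)phenyl trifluoromethanesulfonate | COc1ccc(OC)c(OS(=O)(=O)C(F)(F)F)c1[Si](C)(C)C | intermediate
13 | 3,6-dimethoxybenzyne (not isolated) | COC1=CC=C(OC)C#C1 | intermediate
14 | methyl 6-(3,6-dimethoxy-2H-benzoxet-2-yl)-5-methylhex-5-enoate (not isolated) | COC(=O)CCCC(C)=CC1Oc2c1c(OC)ccc2OC | intermediate
15 | methyl 7-(2,5-dimethoxy-6-oxocyclohexa-2,4-dien-1-ylidene)-5-methylhept-5-enoate, the o-quinone methide (not isolated) | COC(=O)CCCC(C)=CC=C1C(OC)=CC=C(OC)C1=O | intermediate
16 | rac-methyl 4-(5,8-dimethoxy-2-methyl-2H-chromen-2-yl)butanoate | COC(=O)CCCC1(C)C=Cc2c(OC)ccc(OC)c2O1 | intermediate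
17 | iminium chloride from 16 and the chloroiminium reagent (not isolated) | COC(=O)CCCC1(C)C=Cc2c(OC)c(C=[N+](C)C)cc(OC)c2O1.[Cl-] | intermediate
18 | rac-methyl 4-(6-formyl-5,8-dimethoxy-2-methyl-2H-chromen-2-yl)butanoate | COC(=O)CCCC1(C)C=Cc2c(OC)c(C=O)cc(OC)c2O1 | intermediate
19 | 6-[6-(1-hydroxyethyl)-5,8-dimethoxy-2-methyl-2H-chromen-2-yl]hexan-2-one, as its magnesium alkoxide (not isolated) | CC(=O)CCCC1(C)C=Cc2c(OC)c(C(C)O)cc(OC)c2O1 | intermediate
20 | rac-5-[6-(1-hydroxyethyl)-5,8-dimethoxy-2-methyl-2H-chromen-2-yl]-2-methylpentan-2-ol (carbinol epimers) | CC(C)(O)CCCC1(C)C=Cc2c(OC)c(C(C)O)cc(OC)c2O1 | intermediate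
21 | rac-1-[2-(4-hydroxy-4-methylpentyl)-5,8-dimethoxy-2-methyl-2H-chromen-6-yl]ethanone | CC(C)(O)CCCC1(C)C=Cc2c(OC)c(C(C)=O)cc(OC)c2O1 | intermediate
22 | 1-[(2S)-2-(4-hydroxy-4-methylpentyl)-5,8-dimethoxy-2-methyl-2H-chromen-6-yl]ethanone | CC(C)(O)CCC[C@@]1(C)C=Cc2c(OC)c(C(C)=O)cc(OC)c2O1 | intermediate
23 | 4-(methoxymethoxy)benzaldehyde | COCOc1ccc(C=O)cc1 | starting material
24 | 3-hydroxy-1-[(2S)-2-(4-hydroxy-4-methylpentyl)-5,8-dimethoxy-2-methyl-2H-chromen-6-yl]-3-[4-(methoxymethoxy)phenyl]propan-1-one (carbinol epimers, not isolated) | CC(C)(O)CCC[C@@]1(C)C=Cc2c(OC)c(C(=O)CC(O)c3ccc(OCOC)cc3)cc(OC)c2O1 | intermediate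
25 | (2E)-1-[(2S)-2-(4-hydroxy-4-methylpentyl)-5,8-dimethoxy-2-methyl-2H-chromen-6-yl]-3-[4-(methoxymethoxy)phenyl]prop-2-en-1-one | CC(C)(O)CCC[C@@]1(C)C=Cc2c(OC)c(C(=O)/C=C/c3ccc(OCOC)cc3)cc(OC)c2O1 | intermediate
26 | (2S)-2-(4-hydroxy-4-methylpentyl)-6-{(2E)-3-[4-(methoxymethoxy)phenyl]prop-2-enoyl}-2-methyl-2H-chromene-5,8-dione (not isolated) | CC(C)(O)CCC[C@@]1(C)C=CC2=C(O1)C(=O)C=C(C(=O)/C=C/c3ccc(OCOC)cc3)C2=O | intermediate
27 | (2E)-1-[(2S)-5,8-dihydroxy-2-(4-hydroxy-4-methylpentyl)-2-methyl-2H-chromen-6-yl]-3-[4-(methoxymethoxy)phenyl]prop-2-en-1-one | CC(C)(O)CCC[C@@]1(C)C=Cc2c(O)c(C(=O)/C=C/c3ccc(OCOC)cc3)cc(O)c2O1 | intermediate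
28 | (2E)-1-[(2S)-5,8-dihydroxy-2-(4-hydroxy-4-methylpentyl)-2-methyl-2H-chromen-6-yl]-3-(4-hydroxyphenyl)prop-2-en-1-one (CNP0322520.1) | CC(C)(O)CCC[C@@]1(C)C=Cc2c(O)c(C(=O)/C=C/c3ccc(O)cc3)cc(O)c2O1 | target

Total step count: 12. Longest linear sequence: 11 steps (steps 2 to 12, from 2,5-dimethoxyphenol 5); step 1 is the side branch that supplies enal 4.

**Steps most likely to fail**

Step 5 (aryne capture and ring enlargement). The zwitterion formed after carbonyl-oxygen addition may be drained by proton transfer from the γ-methyl or γ-methylene group of the enal, and quinone methide 15 may be intercepted by a second aryne before it closes, so that conversion to the chromene stalls. The fallback leaves the aryne and sets out from phenol 5 and enal 4. These are heated with phenylboronic acid and a catalytic amount of propionic acid in toluene with removal of water, which should condense specifically at the only free ortho position of 5 to give methyl 6-(5,8-dimethoxy-2-phenyl-4H-1,3,2-benzodioxaborinin-4-yl)-5-methylhex-5-enoate F1. On continued heating F1 fragments to the same o-quinone methide 15, which closes to the chromene, and the route is rejoined at 16.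

Step 9 (kinetic resolution). The oxidant may discriminate poorly between the two enantiomers, because the peri 5-methoxy group and the flexible chain at C2 can level the two diastereomeric approaches, or it may discriminate in the opposite sense; high enantiopurity would then cost most of the material. The fallback replaces the catalytic selection by a physical separation. It sets out from racemic 21, which is resolved by preparative supercritical-fluid chromatography on an amylose tris(3,5-dimethylphenylcarbamate) phase, the (S)-enantiomer being assigned by correlation with the residue of a small-scale run of step 9. It comes back at 22 and makes no compound outside the list (F0).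

Step 11 (oxidative demethylation on the full chalcone). The acylquinone 26 may be captured by water or nitrate, the chromene double bond may be oxidised, or the ring-B acetal may be lost and the freed phenol oxidised before the reduction is applied. The fallback moves the change of oxidation level ahead of the enone. It sets out from 22 and comes back at target 28:

- 22 is treated with (NH4)2Ce(NO3)6 in MeCN/H2O and then with aq. Na2S2O4, which should give, through (2S)-6-acetyl-2-(4-hydroxy-4-methylpentyl)-2-methyl-2H-chromene-5,8-dione F2, the hydroquinone 1-[(2S)-5,8-dihydroxy-2-(4-hydroxy-4-methylpentyl)-2-methyl-2H-chromen-6-yl]ethanone F3.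
- MOMCl and i-Pr2NEt should protect only the non-chelated 8-hydroxyl, giving 1-[(2S)-5-hydroxy-2-(4-hydroxy-4-methylpentyl)-8-(methoxymethoxy)-2-methyl-2H-chromen-6-yl]ethanone F4.
- Claisen–Schmidt condensation of this 2'-hydroxyacetophenone with 23 (KOH, EtOH) should give (2E)-1-[(2S)-5-hydroxy-2-(4-hydroxy-4-methylpentyl)-8-(methoxymethoxy)-2-methyl-2H-chromen-6-yl]-3-[4-(methoxymethoxy)phenyl]prop-2-en-1-one F5.
- HCl in MeOH removes both acetals to give 28.

**Further compounds**

F1 | step 5 | methyl 6-(5,8-dimethoxy-2-phenyl-4H-1,3,2-benzodioxaborinin-4-yl)-5-methylhex-5-enoate | COC(=O)CCCC(C)=CC1OB(c2ccccc2)Oc2c1c(OC)ccc2OC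
F0 | step 9 | none | none
F2 | step 11 | (2S)-6-acetyl-2-(4-hydroxy-4-methylpentyl)-2-methyl-2H-chromene-5,8-dione | CC(C)(O)CCC[C@@]1(C)C=CC2=C(O1)C(=O)C=C(C(C)=O)C2=O
F3 | step 11 | 1-[(2S)-5,8-dihydroxy-2-(4-hydroxy-4-methylpentyl)-2-methyl-2H-chromen-6-yl]ethanone | CC(C)(O)CCC[C@@]1(C)C=Cc2c(O)c(C(C)=O)cc(O)c2O1
F4 | step 11 | 1-[(2S)-5-hydroxy-2-(4-hydroxy-4-methylpentyl)-8-(methoxymethoxy)-2-methyl-2H-chromen-6-yl]ethanone | CC(C)(O)CCC[C@@]1(C)C=Cc2c(O)c(C(C)=O)cc(OCOC)c2O1
F5 | step 11 | (2E)-1-[(2S)-5-hydroxy-2-(4-hydroxy-4-methylpentyl)-8-(methoxymethoxy)-2-methyl-2H-chromen-6-yl]-3-[4-(methoxymethoxy)phenyl]prop-2-en-1-one | CC(C)(O)CCC[C@@]1(C)C=Cc2c(O)c(C(=O)/C=C/c3ccc(OCOC)cc3)cc(OCOC)c2O1
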